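Early on, the first minutes could be seen in the beta run, while the readings of the epsilon run, which is the asked flask itself, began after them.

| flask | substrate | free catalyst | temperature | remark | time |
|---|---|---|---|---|---|
| epsilon | 0.010 M | 13 mol% | 60 °C | the very flask that is asked about, followed so far |  |
| beta | 0.015 M | 13 mol% | 55 °C | run made earlier |  |
| flask | 0.010 M | 13 mol% | 60 °C |  | 8.0 h |

| epsilon: time / min | epsilon: product / % | beta: time / min | beta: product / % |
|---|---|---|---|
| 40.0 | 62.5 | 1.33 | 33.1 |
| 60.0 | 68.6 | 2.50 | 44.0 |
| 120 | 75.8 | 4.00 | 47.4 |
| 180 | 75.9 | 6.00 | 48.1 |
| 300 | 77.8 | 10.0 | 50.5 |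
| 480 | 77.6 | 20.0 | 55.5 |

(scatter of a reading: 0.5 percentage points)

- Saturday's: change nothing and wait 4.0 h more
- Sunday's: at 8.0 h raise the temperature by 25 K, then wait 4.0 h
- Monday's: at 8.0 h add free catalyst, 100 % of the amount charged, then wait 4.0 h
- Friday's: at 8.0 h take out 90 % of the product then present, then wait 4.0 h

- what is taken out of product is counted as made
- additions bring no volume worth counting

- product, in percent of the substrate first charged, at 8.0 h
- the remedy with the largest gain of product, or "none" below 2 percentage points (Saturday's / Sunday's / Monday's / Friday's / none)
- product present, with what was taken out counted in, in percent of the substrate first charged, after Saturday's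
- product present, with what was taken out counted in, in percent of the substrate first charged, after Monday's

I built a ladder of times from these readings. On the fastest rung, the beta run reached 33.1 % at 1.33 min and slowed near 47.4 % by 4.00 min, a burst with a read time constant of 1.11 min, and then crept on to 55.5 % at 20.0 min. On the next rung, the epsilon run, at another temperature and charge than the beta run, closed its gap to a read plateau of 77.7 % with a read time constant of 38.5 min, much slower than the burst read in the beta run. On the top rung, its last two readings differed by less than their scatter, so those were the readings to watch.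

The readings did not exclude a dying catalyst, but I committed to a balance, that is, thermodynamic control. I carried the stop ratio, product over charged substrate that is not product, 3.48. So I took 77.7 % for now and after Saturday's, and expected no gain from Monday's. I could not reckon Sunday's, since I had no plateau read at another temperature. By my reckoning Friday's left the asked flask a pool of 30.1 % of the charge, and the ratio rebuilt product there to 23.4 %. That is a gain of 16 percentage points, and the wait spans 6.24 slow time constants. I therefore chose Friday's.

The forecast gave 77.7 % for now, 77.8 % after Saturday's, and 93 % after Monday's, its choice, which parted from mine. Its ground was: “The likeliest reading is that the catalyst dies in two stages, leaving substrate unused.”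

The flask stood at 77.5 % and stayed at 77.5 % after Saturday's. Friday's gained most, 15 points against my 16 points, Sunday's changed product by −33 points, and Monday's gave 73.4 %.

    substrate + free catalyst ⇌ catalyst intermediate A (K = 4700 M⁻¹, k = 14.0 M⁻¹ s⁻¹, Ea = 55.0 kJ mol⁻¹, ΔH = 19.0 kJ mol⁻¹)
    catalyst intermediate A ⇌ catalyst intermediate B (K = 0.740, k = 1.00 s⁻¹, Ea = 78.0 kJ mol⁻¹, ΔH = −82.0 kJ mol⁻¹)
    catalyst intermediate B ⇌ free catalyst + product (K = 0.0260 M, k = 0.280 s⁻¹, Ea = 82.0 kJ mol⁻¹, ΔH = −28.0 kJ mol⁻¹)
    substrate ⇌ dormant form (K = 19.0, k = 0.0170 s⁻¹, Ea = 82.0 kJ mol⁻¹, ΔH = −34.0 kJ mol⁻¹)
    (constants at 60 °C)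

The stop ratio predicted 77.7 % again for the neighbouring flask with 32 mol% of free catalyst, but that flask stood at 71.6 %, a ratio of 2.52. At 480 min, product over substrate plus dormant form, leaving out what catalyst intermediates A and B held, was 4.52 in the asked flask and 4.52 in that neighbour.

The earlier runs and the new flask were generated by integration on assumed constants; noise was put on by code.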